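## Structural features

The target is a flavone. Ring A, a phloroglucinol-type benzene (C4a, C5–C8, C8a), is fused along C4a–C8a to the 4-pyranone ring C; ring B is a 4-hydroxyphenyl group on C2; C8 carries a ten-carbon chain through a benzylic CH2. The chain is CH2–CH(isopropenyl)–CH2–CH2–C(CH3)=CH2. Its single stereocentre (R) is homobenzylic and allylic, has no stereogenic neighbour and no acidic hydrogen, so it cannot epimerise through an enolate but would be erased if the isopropenyl double bond migrated. The fragile groups are the two 1,1-disubstituted alkenes and the three phenols: the alkenes give tertiary cations with acid (the 7-OH can then close a chroman ring), add electrophilic halogen and exclude hydrogenolysis, and 5-OH is hydrogen-bonded to the C4 carbonyl. The real difficulty is regiochemical: a branched chiral alkyl group must sit on C8, not on C6 or on oxygen, of a ring whose three oxygens look alike, and ring C must close onto the oxygen next to that chain. The feature exploited is that C8 lies between two oxygen-bearing carbons (C7, C8a) and para to the third (C5). That pattern results when a chain-bearing siloxyalkyne (its two carbons become C8 and C8a) joins a 3-alkoxycyclobutenone (its C1–C4 become C7, C4a, C5 and C6). The chain and its stereocentre are the skeleton of (R)-limonene opened at the ring double bond. The ring CH2 next to the former alkene CH becomes the benzylic CH2, and that alkene CH (aldehyde, then ester carbon) becomes the siloxy carbon C8a. C8 itself is the carbon inserted from dibromomethane and the terminal =CH2 comes from a Wittig reagent, so all ten limonene carbons are kept, nine in the chain and one in ring A. Because both oxygens flanking C8 are later protected identically, the labels C7 and C8a of that intermediate are interchangeable, which makes the subsequent ring substitution regiochemically unambiguous.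

## Logic of the disconnections

28 ⇐ 27. The O–CH2Ph bond at C5 is cut last. The C5 oxygen is the one that must stay masked while ring C closes, so that only the other ortho oxygen can cyclise, and its ether must survive fluoride. Nothing is gained in skeleton; the gain is that the only deprotection needing a Lewis acid is isolated at the end. The forward step must work without protic acid or hydrogen, which points to cleavage assisted by chelation to the C4 carbonyl.

27 ⇐ 24. The O1–C2 bond of ring C and three O–Si bonds are cut. This removes the pyranone ring and leaves an open aryl ynone. The forward step must close in the 6-endo and not the 5-exo mode, so the triple bond is first converted into an enaminone before the phenoxide is released.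

24 ⇐ 18 + 22. The C4a–C4 bond between ring A and the carbonyl is cut. This is the most convergent cut, dividing the molecule into a ring A halide with the chain and a three-carbon acyl unit carrying ring B. The forward step needs an aryl anion flanked by two ortho ethers and an acyl donor that stops at the ketone.

22 ⇐ 20 + 21, and 20 ⇐ 19. The bond between ring B and the alkyne carbon and the O–Si bond are cut. This leads to two catalogue compounds; the demand is only that the amine base does not add to the electron-poor alkyne.

18 ⇐ 17 ⇐ 16. The C4a–I bond and the O–Si bond at C7 are cut. Iodine marks the carbon that becomes C4a. Making the two oxygens beside C8 identical renders the two free ring positions equivalent, so no regiochemical choice remains. The forward iodination must be faster on the ring than on the two alkenes.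

16 ⇐ 8 + 11. The C7–C8, C4a–C8a and C6–C7 bonds are cut and ring A disappears. The chain is placed between two oxygens by construction and the three oxygens emerge differentiated. An alkyne and a four-membered ring replace a pentasubstituted arene, and the stereocentre is not touched. The forward step demands a regiospecific ketene–alkyne union and a ketene that prefers the alkyne to the side-chain alkenes.

11 ⇐ 9 + 10. The vinylic C–O bond is cut, an exchange of the alkoxy group on a commercial vinylogous ester. The only demand is that the strained enone survives the acid catalyst.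

8 ⇐ 5. The two bonds to the inserted alkyne carbon (to the benzylic CH2 and to the oxygen-bearing carbon) and the O–Si bond are cut, which returns a stable ester. The forward step is a one-flask ester-to-ynolate homologation with O-silylation. It must tolerate strong base without touching the stereocentre, which is β to the carbonyl and not acidic.

5 ⇐ 4 ⇐ 3 ⇐ 2 ⇐ 1. The C=CH2 bond, the ester O–CH3 bond and the aldehyde-to-acid oxidation are undone, and the C1–C2 bond of the six-membered ring is re-formed. This reaches a commercial terpene epoxide that already holds the stereocentre, the isopropenyl group and the correct spacing. Cleavage must occur only at the former ring alkene (secured by starting from its epoxide) and the oxidations must spare the isopropenyl group.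

## Other disconnections considered

Alternative 1: The cut is the ring C–O bond of a γ-lactone, tracing the chain stereocentre back to the prochiral ketone 3-(prop-1-en-2-yl)cyclobutan-1-one A1. In the forward step a flavin-dependent Baeyer–Villiger monooxygenase of the cyclohexanone monooxygenase family, with O2 and recycled NADPH, would insert oxygen into one of the two enantiotopic ring bonds of A1. This would give (4S)-4-(prop-1-en-2-yl)dihydrofuran-2(3H)-one A2 and set the stereocentre.
- In favour: the stereocentre is made catalytically with air as oxidant, and the two arms of A2 are chemically distinct. The configuration fits if the O-bearing CH2 becomes the benzylic carbon and the acyl arm grows into the 3-methylbut-3-enyl arm.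
- Against: the step solves only the stereocentre, which the chosen plan takes from the terpene at no cost. A2 holds seven of the ten chain carbons and none of ring A. An sp3–sp2 coupling of a β-branched primary electrophile with a trioxygenated aryl metal, a second coupling for the isopropenyl terminus and a separate answer to C8 versus C6 would all still be needed. Enantiotopic discrimination by a small, remote isopropenyl group is not assured.
- Comparison: on structure the chosen plan starts with more of the skeleton in place. On mechanism, enzyme-controlled group selection replaces a route with no stereo-forming step at all. On step economy the alternative is longer. It is the better plan in one respect: it does not depend on the optical purity of a natural terpene and could in principle be steered to either antipode. Once set, the stereocentre is equally robust in both plans.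

Alternative 2: The cut is the C4a–C4 and C4–C3 bonds. The ring A iodide A3 (chain between two methoxymethyl ethers, benzyl ether at C5), carbon monoxide and 1-ethynyl-4-(methoxymethoxy)benzene A4 would combine under PdCl2(PPh3)2, CuI and triethylamine. The sequence is oxidative addition of zerovalent palladium, CO insertion, acetylide transfer and reductive elimination, giving the ynone A5, which closes to ring C in the next step.
- In favour: two C–C bonds and the whole carbon skeleton in one convergent step, no strongly basic organometallic, and alkenes that do not interfere.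
- Against: it presupposes A3, so the hard question of placing the chain on C8 of a regiodefined ring A is left open. A doubly ortho-substituted, electron-rich iodide inserts palladium and CO slowly, so direct non-carbonylative coupling could compete. The methoxymethyl ethers must later be removed with acid, which endangers both alkenes and invites chroman formation.
- Comparison: at the ynone stage the two plans are equal in step count (one step from an aryl iodide). The carbonylation is the better of the two in functional-group tolerance, because it avoids the aryllithium of step 12. As a strategy-defining cut it simplifies less than the benzannulation, and its acid-labile protecting groups are a disadvantage against the fluoride-labile silyl ethers used here. It is complementary rather than competing and could be grafted onto 18.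

Alternative 3: The cut is the C4a–C5 bond of ring A. In the forward step Mg(OMe)2 would deprotonate the chain of the pyranone keto ester A6 (a 2-aryl-4-pyranone carrying at C8a the unit CH(chain)–CO–CH2–CO2Me). The vinylogous enolate running through C8 would attack the ester from C4a, and the new ring would aromatise to the 5,7-diol A7, the target as its 4'-methoxymethyl ether.
- In favour: it is biomimetic; ring A appears with both hydroxyls free; the chain position is fixed before the ring exists; no halogenation, no debenzylation and no bulky silyl groups are needed.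
- Against: A6 is a polycarbonyl compound whose most acidic site is the C6 methylene, not C8, so the productive enolate is a minor, doubly deprotonated species. O-acylation to a pyranopyranone and methoxide opening of the pyranone are plausible competitors. Building A6 needs alkylation with a β-branched chiral ten-carbon halide that limonene does not supply directly, because one carbon must be lost. The final methoxymethyl removal again needs acid.
- Comparison: on structure both plans fix C8 by construction and are equal there. On mechanism the benzannulation is governed by orbital polarisation in a pericyclic cascade, whereas the Claisen closure relies on kinetic selection among several enolates. On post-key-step economy the alternative is the better plan (one deprotection against five steps). That gain is likely to be spent in assembling A6.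

Key step: step 7

Assumption: N-methoxy-N-methylprop-2-ynamide 21 is taken as a catalogue reagent; if it is not in stock, one carbodiimide coupling of propiolic acid with N,O-dimethylhydroxylamine supplies it.

Remark: 1 is the commercial epoxide of (R)-limonene, a mixture of the two epimers at the epoxide carbons; both converge on 2 because these carbons become carbonyl carbons.

## Route

Step 1
Reactants: 1 (4R)-1-methyl-4-(prop-1-en-2-yl)-7-oxabicyclo[4.1.0]heptane [(+)-limonene 1,2-oxide, mixture of epoxide epimers]
Product: 2 (3R)-6-oxo-3-(prop-1-en-2-yl)heptanal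
Conditions: H5IO6 (1.1 equiv), THF/H2O, 0 °C → rt
Reagents that add atoms: water, O
Why: Periodic acid opens the epoxide to the diol and cleaves it in the same flask (Malaprade glycol cleavage), so only the former ring alkene is cut and the isopropenyl group is spared; the stereocentre is not involved.

Step 2
Reactants: 2 (3R)-6-oxo-3-(prop-1-en-2-yl)heptanal
Product: 3 (3R)-6-oxo-3-(prop-1-en-2-yl)heptanoic acid
Conditions: NaClO2, NaH2PO4, 2-methylbut-2-ene, t-BuOH/H2O, 0 °C → rt
Reagents that add atoms: sodium chlorite, [Na+].[O-]Cl=O
Why: Pinnick oxidation converts the aldehyde selectively; the excess trisubstituted alkene scavenges hypochlorous acid before it can reach the isopropenyl group, and the ketone is inert.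

Step 3
Reactants: 3 (3R)-6-oxo-3-(prop-1-en-2-yl)heptanoic acid
Product: 4 methyl (3R)-6-oxo-3-(prop-1-en-2-yl)heptanoate
Conditions: MeI, K2CO3, DMF, rt
Reagents that add atoms: iodomethane, CI
Why: Carboxylate O-alkylation under weakly basic, acid-free conditions; K2CO3 does not enolise the ketone enough for C-methylation and the alkene sees no acid.

Step 4
Reactants: 4 methyl (3R)-6-oxo-3-(prop-1-en-2-yl)heptanoate
Product: 5 methyl (3R)-6-methyl-3-(prop-1-en-2-yl)hept-6-enoate
Conditions: Ph3PCH3Br, NaN(SiMe3)2, THF, 0 °C; then 4, 0 °C → rt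
Reagents that add atoms: methyltriphenylphosphonium bromide, C[P+](c1ccccc1)(c1ccccc1)c1ccccc1.[Br-]
Why: Wittig methylenation; the unstabilised ylide reacts with the ketone far faster than with the ester, and the stereocentre, β to the ester and γ to the ketone, is not acidic.

Step 5
Reactants: 5 methyl (3R)-6-methyl-3-(prop-1-en-2-yl)hept-6-enoate
Product: 8 triisopropyl{[(4R)-7-methyl-4-(prop-1-en-2-yl)oct-7-en-1-yn-1-yl]oxy}silane, via dibromoketone enolate 6 (not isolated), via lithium ynolate 7 (not isolated)
Conditions: CH2Br2, LiTMP (lithium 2,2,6,6-tetramethylpiperidide), THF, −78 °C; then 5; LiN(SiMe3)2; n-BuLi, −78 → 0 °C; then i-Pr3SiCl, −78 °C → rt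
Reagents that add atoms: dibromomethane, BrCBr; chlorotriisopropylsilane, CC(C)[Si](Cl)(C(C)C)C(C)C
Why: Kowalski homologation: dibromomethyllithium acylation gives enolate 6, bromine–lithium exchange gives a carbenoid whose alkyl group shifts to the carbenoid carbon to form ynolate 7, and the bulky silyl chloride traps 7 on oxygen. The migrating CH2 is not the stereocentre, which stays β to all anionic sites.

Step 6
Reactants: 9 3-ethoxycyclobut-2-en-1-one; 10 benzyl alcohol
Product: 11 3-(benzyloxy)cyclobut-2-en-1-one
Conditions: 10 (3 equiv), camphorsulfonic acid (5 mol %), toluene, 45 °C, 100 mbar (EtOH removed)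
Reagents that add atoms: none
Why: Acid-catalysed transetherification of a vinylogous ester by addition–elimination at the β-carbon, driven by removal of the more volatile ethanol; benzyl is chosen because a benzyl enol ether has no low-energy sigmatropic pathway at the temperature of the next step.

Step 7
Reactants: 8 triisopropyl{[(4R)-7-methyl-4-(prop-1-en-2-yl)oct-7-en-1-yn-1-yl]oxy}silane; 11 3-(benzyloxy)cyclobut-2-en-1-one
Product: 16 5-(benzyloxy)-2-[(2R)-5-methyl-2-(prop-1-en-2-yl)hex-5-en-1-yl]-3-[(triisopropylsilyl)oxy]phenol, via vinylketene 12 (not isolated), via vinylcyclobutenone 13 (not isolated), via dienylketene 14 (not isolated), via cyclohexadienone 15 (not isolated)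
Conditions: 11 (1.3 equiv, added in portions), toluene (0.3 M), 80 °C then 110 °C, argon
Reagents that add atoms: none
Why: Heating 11 triggers conrotatory four-electron ring opening to vinylketene 12. The ketene C=C then adds to 8 in a regiospecific [2+2] cycloaddition, the chain-bearing alkyne carbon (β to oxygen, the nucleophilic terminus) bonding to the ketene carbonyl carbon; this forms C7–C8 and C4a–C8a and gives 13. A second four-electron opening converts 13 into dienylketene 14, whose six-electron electrocyclisation forms C6–C7 and closes ring A as 15, and tautomerisation delivers phenol 16. The closest known reaction type is the thermal benzannulation of cyclobutenones with siloxyalkynes to resorcinol monosilyl ethers (Danheiser benzannulation), here with an alkoxy group on C3 of the four-carbon partner. Ring A is closed in a pericyclic six-electron mode and all its carbons end sp2, so no new stereocentre arises; the stereocentre of 13 is transient and the chain stereocentre, two atoms from the reacting alkyne carbon, takes no part. The regiochemistry rests on the polarisation of the ynol ether against the electrophilic ketene carbon, which places the chain between the new OH and the OSi carbon and the OBn para to it. Chemoselectivity over the two 1,1-disubstituted alkenes rests on the much higher nucleophilicity of the siloxyalkyne, supported by adding 11 in portions so that 12 always meets an excess of 8.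

Step 8
Reactants: 16 5-(benzyloxy)-2-[(2R)-5-methyl-2-(prop-1-en-2-yl)hex-5-en-1-yl]-3-[(triisopropylsilyl)oxy]phenol
Product: 17 {[5-(benzyloxy)-2-[(2R)-5-methyl-2-(prop-1-en-2-yl)hex-5-en-1-yl]-1,3-phenylene]bis(oxy)}bis(triisopropylsilane)
Conditions: i-Pr3SiOTf, 2,6-lutidine, CH2Cl2, 0 °C → rt
Reagents that add atoms: triisopropylsilyl trifluoromethanesulfonate, CC(C)[Si](OS(=O)(=O)C(F)(F)F)(C(C)C)C(C)C
Why: Silylation of a phenol with a silyl triflate buffered by a hindered base, so the alkenes see no acid. Using the same silyl group on both oxygens makes the two remaining ring CH positions equivalent (exchanged by rotation about the aryl–CH2 bond).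

Step 9
Reactants: 17 {[5-(benzyloxy)-2-[(2R)-5-methyl-2-(prop-1-en-2-yl)hex-5-en-1-yl]-1,3-phenylene]bis(oxy)}bis(triisopropylsilane)
Product: 18 {[5-(benzyloxy)-4-iodo-2-[(2R)-5-methyl-2-(prop-1-en-2-yl)hex-5-en-1-yl]-1,3-phenylene]bis(oxy)}bis(triisopropylsilane)
Conditions: N-iodosuccinimide (1.05 equiv), CH2Cl2, 0 °C, dark
Reagents that add atoms: N-iodosuccinimide, O=C1CCC(=O)N1I
Why: Electrophilic aromatic iodination of a ring activated by three oxygens, expected to outpace attack on unactivated alkenes in an aprotic, acid-free medium; either free position gives the same iodide, and with no free hydroxyl present iodoetherification is excluded.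

Step 10
Reactants: 19 4-iodophenol
Product: 20 (4-iodophenoxy)triisopropylsilane
Conditions: i-Pr3SiCl, imidazole, DMF, rt
Reagents that add atoms: chlorotriisopropylsilane, CC(C)[Si](Cl)(C(C)C)C(C)C
Why: Standard phenol silylation; the triisopropylsilyl ether resists the amine and organolithium of the next two steps and falls off with the ring A silyl groups later.

Step 11
Reactants: 20 (4-iodophenoxy)triisopropylsilane; 21 N-methoxy-N-methylprop-2-ynamide
Product: 22 N-methoxy-N-methyl-3-{4-[(triisopropylsilyl)oxy]phenyl}prop-2-ynamide
Conditions: PdCl2(PPh3)2 (2 mol %), CuI (4 mol %), Et3N, THF, rt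
Reagents that add atoms: none
Why: Sonogashira coupling of an aryl iodide with a terminal alkyne; a tertiary amine is used so that no N–H amine adds to the electron-poor triple bond.

Step 12
Reactants: 18 {[5-(benzyloxy)-4-iodo-2-[(2R)-5-methyl-2-(prop-1-en-2-yl)hex-5-en-1-yl]-1,3-phenylene]bis(oxy)}bis(triisopropylsilane); 22 N-methoxy-N-methyl-3-{4-[(triisopropylsilyl)oxy]phenyl}prop-2-ynamide
Product: 24 1-{6-(benzyloxy)-3-[(2R)-5-methyl-2-(prop-1-en-2-yl)hex-5-en-1-yl]-2,4-bis[(triisopropylsilyl)oxy]phenyl}-3-{4-[(triisopropylsilyl)oxy]phenyl}prop-2-yn-1-one, via aryllithium 23 (not isolated)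
Conditions: n-BuLi (1.05 equiv), THF, −78 °C; then 22, −78 → −40 °C; cold aq. NH4Cl
Reagents that add atoms: none
Why: Iodine–lithium exchange followed by acyl substitution at an N-methoxy-N-methyl amide (Weinreb ketone synthesis), which stops at the ketone. At −78 °C migration of the bulky silyl group from oxygen to the carbanion is not expected, and the cold quench keeps the liberated hydroxylamine from adding to the ynone.

Step 13
Reactants: 24 1-{6-(benzyloxy)-3-[(2R)-5-methyl-2-(prop-1-en-2-yl)hex-5-en-1-yl]-2,4-bis[(triisopropylsilyl)oxy]phenyl}-3-{4-[(triisopropylsilyl)oxy]phenyl}prop-2-yn-1-one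
Product: 27 5-(benzyloxy)-7-hydroxy-2-(4-hydroxyphenyl)-8-[(2R)-5-methyl-2-(prop-1-en-2-yl)hex-5-en-1-yl]-4H-chromen-4-one, via enaminone 25 (not isolated), via desilylated enaminone 26 (not isolated)
Conditions: Et2NH, EtOH/THF, rt; then Bu4NF, THF, rt → 45 °C
Reagents that add atoms: none
Why: Conjugate addition of the secondary amine turns the ynone into a β-amino enone, so the phenoxide released by fluoride can only attack the β-carbon (addition–elimination, 6-endo) and no five-membered aurone can form. Only the oxygen ortho to the ketone that is not benzylated can cyclise, which fixes the chain at C8.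

Step 14
Reactants: 27 5-(benzyloxy)-7-hydroxy-2-(4-hydroxyphenyl)-8-[(2R)-5-methyl-2-(prop-1-en-2-yl)hex-5-en-1-yl]-4H-chromen-4-one
Product: 28 5,7-dihydroxy-2-(4-hydroxyphenyl)-8-[(2R)-5-methyl-2-(prop-1-en-2-yl)hex-5-en-1-yl]-4H-chromen-4-one
Conditions: MgBr2·OEt2 (4 equiv), toluene/Et2O, 70 °C; dilute aq. HCl work-up
Reagents that add atoms: none
Why: Chelation of magnesium between the C4 carbonyl and the peri ether oxygen activates only the 5-O-benzyl group for bromide attack at the benzylic carbon; this Lewis-acid debenzylation needs neither hydrogen nor protic acid, so the alkenes and the stereocentre should be preserved.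

## Compound list

1 | (4R)-1-methyl-4-(prop-1-en-2-yl)-7-oxabicyclo[4.1.0]heptane [(+)-limonene 1,2-oxide] | CC12OC1C[C@@H](CC2)C(C)=C | starting material
2 | (3R)-6-oxo-3-(prop-1-en-2-yl)heptanal | O=CC[C@@H](CCC(C)=O)C(C)=C | intermediate
3 | (3R)-6-oxo-3-(prop-1-en-2-yl)heptanoic acid | OC(=O)C[C@@H](CCC(C)=O)C(C)=C | intermediate
4 | methyl (3R)-6-oxo-3-(prop-1-en-2-yl)heptanoate | COC(=O)C[C@@H](CCC(C)=O)C(C)=C | intermediate
5 | methyl (3R)-6-methyl-3-(prop-1-en-2-yl)hept-6-enoate | COC(=O)C[C@@H](CCC(C)=C)C(C)=C | intermediate
6 | lithium (4R)-1,1-dibromo-7-methyl-4-(prop-1-en-2-yl)octa-1,7-dien-2-olate | [Li+].[O-]C(=C(Br)Br)C[C@@H](CCC(C)=C)C(C)=C | intermediate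
7 | lithium (4R)-7-methyl-4-(prop-1-en-2-yl)oct-7-en-1-yn-1-olate | [Li+].[O-]C#CC[C@@H](CCC(C)=C)C(C)=C | intermediate
8 | triisopropyl{[(4R)-7-methyl-4-(prop-1-en-2-yl)oct-7-en-1-yn-1-yl]oxy}silane | C=C(C)CC[C@H](CC#CO[Si](C(C)C)(C(C)C)C(C)C)C(C)=C | intermediate
9 | 3-ethoxycyclobut-2-en-1-one | CCOC1=CC(=O)C1 | starting material
10 | benzyl alcohol | OCc1ccccc1 | starting material
11 | 3-(benzyloxy)cyclobut-2-en-1-one | O=C1CC(OCc2ccccc2)=C1 | intermediate
12 | 3-(benzyloxy)buta-1,3-dien-1-one | O=C=CC(=C)OCc1ccccc1 | intermediate
13 | 4-[1-(benzyloxy)ethenyl]-2-[(2R)-5-methyl-2-(prop-1-en-2-yl)hex-5-en-1-yl]-3-[(triisopropylsilyl)oxy]cyclobut-2-en-1-one (both epimers at ring C4) | C=C(C)CC[C@H](CC1=C(O[Si](C(C)C)(C(C)C)C(C)C)C(C(=C)OCc2ccccc2)C1=O)C(C)=C | intermediate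
14 | 5-(benzyloxy)-2-[(2R)-5-methyl-2-(prop-1-en-2-yl)hex-5-en-1-yl]-3-[(triisopropylsilyl)oxy]hexa-1,3,5-trien-1-one | C=C(C)CC[C@H](CC(=C=O)C(O[Si](C(C)C)(C(C)C)C(C)C)=CC(=C)OCc1ccccc1)C(C)=C | intermediate
15 | 5-(benzyloxy)-2-[(2R)-5-methyl-2-(prop-1-en-2-yl)hex-5-en-1-yl]-3-[(triisopropylsilyl)oxy]cyclohexa-2,4-dien-1-one | C=C(C)CC[C@H](CC1=C(O[Si](C(C)C)(C(C)C)C(C)C)C=C(OCc2ccccc2)CC1=O)C(C)=C | intermediate
16 | 5-(benzyloxy)-2-[(2R)-5-methyl-2-(prop-1-en-2-yl)hex-5-en-1-yl]-3-[(triisopropylsilyl)oxy]phenol | C=C(C)CC[C@H](Cc1c(O)cc(OCc2ccccc2)cc1O[Si](C(C)C)(C(C)C)C(C)C)C(C)=C | intermediate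
17 | {[5-(benzyloxy)-2-[(2R)-5-methyl-2-(prop-1-en-2-yl)hex-5-en-1-yl]-1,3-phenylene]bis(oxy)}bis(triisopropylsilane) | C=C(C)CC[C@H](Cc1c(O[Si](C(C)C)(C(C)C)C(C)C)cc(OCc2ccccc2)cc1O[Si](C(C)C)(C(C)C)C(C)C)C(C)=C | intermediate
18 | {[5-(benzyloxy)-4-iodo-2-[(2R)-5-methyl-2-(prop-1-en-2-yl)hex-5-en-1-yl]-1,3-phenylene]bis(oxy)}bis(triisopropylsilane) | C=C(C)CC[C@H](Cc1c(O[Si](C(C)C)(C(C)C)C(C)C)cc(OCc2ccccc2)c(I)c1O[Si](C(C)C)(C(C)C)C(C)C)C(C)=C | intermediate
19 | 4-iodophenol | Oc1ccc(I)cc1 | starting material
20 | (4-iodophenoxy)triisopropylsilane | CC(C)[Si](Oc1ccc(I)cc1)(C(C)C)C(C)C | intermediate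
21 | N-methoxy-N-methylprop-2-ynamide | C#CC(=O)N(C)OC | starting material
22 | N-methoxy-N-methyl-3-{4-[(triisopropylsilyl)oxy]phenyl}prop-2-ynamide | CON(C)C(=O)C#Cc1ccc(O[Si](C(C)C)(C(C)C)C(C)C)cc1 | intermediate
23 | {6-(benzyloxy)-3-[(2R)-5-methyl-2-(prop-1-en-2-yl)hex-5-en-1-yl]-2,4-bis[(triisopropylsilyl)oxy]phenyl}lithium | C=C(C)CC[C@H](Cc1c(O[Si](C(C)C)(C(C)C)C(C)C)cc(OCc2ccccc2)c([Li])c1O[Si](C(C)C)(C(C)C)C(C)C)C(C)=C | intermediate
24 | 1-{6-(benzyloxy)-3-[(2R)-5-methyl-2-(prop-1-en-2-yl)hex-5-en-1-yl]-2,4-bis[(triisopropylsilyl)oxy]phenyl}-3-{4-[(triisopropylsilyl)oxy]phenyl}prop-2-yn-1-one | C=C(C)CC[C@H](Cc1c(O[Si](C(C)C)(C(C)C)C(C)C)cc(OCc2ccccc2)c(C(=O)C#Cc2ccc(O[Si](C(C)C)(C(C)C)C(C)C)cc2)c1O[Si](C(C)C)(C(C)C)C(C)C)C(C)=C | intermediate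
25 | 1-{6-(benzyloxy)-3-[(2R)-5-methyl-2-(prop-1-en-2-yl)hex-5-en-1-yl]-2,4-bis[(triisopropylsilyl)oxy]phenyl}-3-(diethylamino)-3-{4-[(triisopropylsilyl)oxy]phenyl}prop-2-en-1-one | C=C(C)CC[C@H](Cc1c(O[Si](C(C)C)(C(C)C)C(C)C)cc(OCc2ccccc2)c(C(=O)C=C(N(CC)CC)c2ccc(O[Si](C(C)C)(C(C)C)C(C)C)cc2)c1O[Si](C(C)C)(C(C)C)C(C)C)C(C)=C | intermediate
26 | 1-{6-(benzyloxy)-2,4-dihydroxy-3-[(2R)-5-methyl-2-(prop-1-en-2-yl)hex-5-en-1-yl]phenyl}-3-(diethylamino)-3-(4-hydroxyphenyl)prop-2-en-1-one (present as its phenoxides) | C=C(C)CC[C@H](Cc1c(O)cc(OCc2ccccc2)c(C(=O)C=C(N(CC)CC)c2ccc(O)cc2)c1O)C(C)=C | intermediate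
27 | 5-(benzyloxy)-7-hydroxy-2-(4-hydroxyphenyl)-8-[(2R)-5-methyl-2-(prop-1-en-2-yl)hex-5-en-1-yl]-4H-chromen-4-one | C=C(C)CC[C@H](Cc1c(O)cc(OCc4ccccc4)c2c(=O)cc(-c3ccc(O)cc3)oc12)C(C)=C | intermediate
28 | 5,7-dihydroxy-2-(4-hydroxyphenyl)-8-[(2R)-5-methyl-2-(prop-1-en-2-yl)hex-5-en-1-yl]-4H-chromen-4-one | C=C(C)CC[C@H](Cc1c(O)cc(O)c2c(=O)cc(-c3ccc(O)cc3)oc12)C(C)=C | target

## Step count and least certain steps

Total step count: 14. Longest linear sequence: 11 steps (steps 1–5, 7–9, 12–14).

Step 7 (key step). The most likely failure is a slow ring opening of 11: the alkoxy group stabilises the four-membered enone as a vinylogous ester. The temperature then needed may approach that at which the ynol ether undergoes silyl shift from oxygen to carbon, and 12 that does form may dimerise or acylate the product phenol. Fallback: generate 12 without a ring opening.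
- The fallback sets out from 8 and 10. Phosphine-catalysed (PMe3) conjugate addition of 10 to ethyl but-2-ynoate should give ethyl (2E)-3-(benzyloxy)but-2-enoate F1.
- Saponification (LiOH, THF/H2O) gives (2E)-3-(benzyloxy)but-2-enoic acid F2, and (COCl)2 with catalytic DMF gives (2E)-3-(benzyloxy)but-2-enoyl chloride F3.
- Slow addition of Et3N to F3 and 8 in toluene at room temperature forms 12 by 1,4-dehydrochlorination, which is trapped as 13.
- Brief heating at 80 °C carries 13 through 14 and 15, and the route is rejoined at 16.
- Ketene generation from β-alkyl acryloyl chlorides and ketene–siloxyalkyne [2+2] additions are both established reaction types.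

Step 9. Iodination may be retarded by crowding at a position flanked by a triisopropylsilyl ether and a benzyl ether, which would give the reagent time to attack the side-chain alkenes. Fallback: avoid halogen altogether.
- The fallback sets out from 16. Magnesium-phenoxide-directed ortho-formylation (MgCl2, Et3N, paraformaldehyde, MeCN, reflux) should give 6-(benzyloxy)-2-hydroxy-3-[(2R)-5-methyl-2-(prop-1-en-2-yl)hex-5-en-1-yl]-4-[(triisopropylsilyl)oxy]benzaldehyde F4.
- Separately, Sonogashira coupling of 20 with ethynyltrimethylsilane gives trimethyl({4-[(triisopropylsilyl)oxy]phenyl}ethynyl)silane F5, and K2CO3 in MeOH gives (4-ethynylphenoxy)triisopropylsilane F6.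
- The lithium acetylide of F6 (3 equiv) adds to F4 to give 3-(benzyloxy)-2-(1-hydroxy-3-{4-[(triisopropylsilyl)oxy]phenyl}prop-2-yn-1-yl)-6-[(2R)-5-methyl-2-(prop-1-en-2-yl)hex-5-en-1-yl]-5-[(triisopropylsilyl)oxy]phenol F7.
- MnO2 oxidises F7 to 1-{6-(benzyloxy)-2-hydroxy-3-[(2R)-5-methyl-2-(prop-1-en-2-yl)hex-5-en-1-yl]-4-[(triisopropylsilyl)oxy]phenyl}-3-{4-[(triisopropylsilyl)oxy]phenyl}prop-2-yn-1-one F8.
- Et2NH in EtOH closes ring C to 5-(benzyloxy)-8-[(2R)-5-methyl-2-(prop-1-en-2-yl)hex-5-en-1-yl]-7-[(triisopropylsilyl)oxy]-2-{4-[(triisopropylsilyl)oxy]phenyl}-4H-chromen-4-one F9, and Bu4NF returns the route at 27.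

Step 12. Acyl transfer may be incomplete because the aryllithium has two ortho substituents; it may act as a base or add to the triple bond instead of the amide carbonyl. Fallback: use a smaller, more electrophilic partner and adjust the oxidation level afterwards.
- The fallback sets out from 22 and 18. Reduction of 22 with i-Bu2AlH (THF, −78 °C) gives 3-{4-[(triisopropylsilyl)oxy]phenyl}prop-2-ynal F10.
- Addition of 23 (generated from 18 as in step 12) gives 1-{6-(benzyloxy)-3-[(2R)-5-methyl-2-(prop-1-en-2-yl)hex-5-en-1-yl]-2,4-bis[(triisopropylsilyl)oxy]phenyl}-3-{4-[(triisopropylsilyl)oxy]phenyl}prop-2-yn-1-ol F11.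
- MnO2 (or Dess–Martin periodinane) oxidises F11 and the route is rejoined at 24.

Step 14. Traces of HBr from the magnesium salt may add to the alkenes or promote closure of the 7-OH onto the isopropenyl group. Fallback: a nucleophilic instead of a Lewis-acid cleavage. It sets out from 27 and uses NaSEt (excess, DMF, 80–100 °C), which should attack the benzylic carbon in an SN2 displacement; the 5-phenoxide is a good leaving group because it is conjugated with the C4 carbonyl, and the alkenes are inert to thiolate. It ends at 28 and makes no new compound.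

Step 6. The strained enone may oligomerise or hydrolyse under acid before the exchange is complete. Fallback: an acid-free O-benzylation. It sets out from 9: hydrolysis with dilute aqueous HCl gives cyclobutane-1,3-dione F12 (an acidic enol), and Mitsunobu reaction with 10 (PPh3, diisopropyl azodicarboxylate, THF, 0 °C) rejoins the route at 11.

## Further compounds

F1 | step 7 | ethyl (2E)-3-(benzyloxy)but-2-enoate | CCOC(=O)/C=C(\C)OCc1ccccc1
F2 | step 7 | (2E)-3-(benzyloxy)but-2-enoic acid | OC(=O)/C=C(\C)OCc1ccccc1
F3 | step 7 | (2E)-3-(benzyloxy)but-2-enoyl chloride | ClC(=O)/C=C(\C)OCc1ccccc1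
F4 | step 9 | 6-(benzyloxy)-2-hydroxy-3-[(2R)-5-methyl-2-(prop-1-en-2-yl)hex-5-en-1-yl]-4-[(triisopropylsilyl)oxy]benzaldehyde | C=C(C)CC[C@H](Cc1c(O)c(C=O)c(OCc2ccccc2)cc1O[Si](C(C)C)(C(C)C)C(C)C)C(C)=C
F5 | step 9 | trimethyl({4-[(triisopropylsilyl)oxy]phenyl}ethynyl)silane | C[Si](C)(C)C#Cc1ccc(O[Si](C(C)C)(C(C)C)C(C)C)cc1
F6 | step 9 | (4-ethynylphenoxy)triisopropylsilane | C#Cc1ccc(O[Si](C(C)C)(C(C)C)C(C)C)cc1
F7 | step 9 | 3-(benzyloxy)-2-(1-hydroxy-3-{4-[(triisopropylsilyl)oxy]phenyl}prop-2-yn-1-yl)-6-[(2R)-5-methyl-2-(prop-1-en-2-yl)hex-5-en-1-yl]-5-[(triisopropylsilyl)oxy]phenol | C=C(C)CC[C@H](Cc1c(O)c(C(O)C#Cc2ccc(O[Si](C(C)C)(C(C)C)C(C)C)cc2)c(OCc2ccccc2)cc1O[Si](C(C)C)(C(C)C)C(C)C)C(C)=C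
F8 | step 9 | 1-{6-(benzyloxy)-2-hydroxy-3-[(2R)-5-methyl-2-(prop-1-en-2-yl)hex-5-en-1-yl]-4-[(triisopropylsilyl)oxy]phenyl}-3-{4-[(triisopropylsilyl)oxy]phenyl}prop-2-yn-1-one | C=C(C)CC[C@H](Cc1c(O)c(C(=O)C#Cc2ccc(O[Si](C(C)C)(C(C)C)C(C)C)cc2)c(OCc2ccccc2)cc1O[Si](C(C)C)(C(C)C)C(C)C)C(C)=C
F9 | step 9 | 5-(benzyloxy)-8-[(2R)-5-methyl-2-(prop-1-en-2-yl)hex-5-en-1-yl]-7-[(triisopropylsilyl)oxy]-2-{4-[(triisopropylsilyl)oxy]phenyl}-4H-chromen-4-one | C=C(C)CC[C@H](Cc1c(O[Si](C(C)C)(C(C)C)C(C)C)cc(OCc4ccccc4)c2c(=O)cc(-c3ccc(O[Si](C(C)C)(C(C)C)C(C)C)cc3)oc12)C(C)=C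
F10 | step 12 | 3-{4-[(triisopropylsilyl)oxy]phenyl}prop-2-ynal | O=CC#Cc1ccc(O[Si](C(C)C)(C(C)C)C(C)C)cc1
F11 | step 12 | 1-{6-(benzyloxy)-3-[(2R)-5-methyl-2-(prop-1-en-2-yl)hex-5-en-1-yl]-2,4-bis[(triisopropylsilyl)oxy]phenyl}-3-{4-[(triisopropylsilyl)oxy]phenyl}prop-2-yn-1-ol | C=C(C)CC[C@H](Cc1c(O[Si](C(C)C)(C(C)C)C(C)C)cc(OCc2ccccc2)c(C(O)C#Cc2ccc(O[Si](C(C)C)(C(C)C)C(C)C)cc2)c1O[Si](C(C)C)(C(C)C)C(C)C)C(C)=C
F0 | step 14 | none | none
F12 | step 6 | cyclobutane-1,3-dione | O=C1CC(=O)C1
A1 | alternative 1 | 3-(prop-1-en-2-yl)cyclobutan-1-one | CC(=C)C1CC(=O)C1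
A2 | alternative 1 | (4S)-4-(prop-1-en-2-yl)dihydrofuran-2(3H)-one | O=C1C[C@H](CO1)C(C)=C
A3 | alternative 2 | 1-(benzyloxy)-2-iodo-3,5-bis(methoxymethoxy)-4-[(2R)-5-methyl-2-(prop-1-en-2-yl)hex-5-en-1-yl]benzene | C=C(C)CC[C@H](Cc1c(OCOC)cc(OCc2ccccc2)c(I)c1OCOC)C(C)=C
A4 | alternative 2 | 1-ethynyl-4-(methoxymethoxy)benzene | C#Cc1ccc(OCOC)cc1
A5 | alternative 2 | 1-{6-(benzyloxy)-2,4-bis(methoxymethoxy)-3-[(2R)-5-methyl-2-(prop-1-en-2-yl)hex-5-en-1-yl]phenyl}-3-[4-(methoxymethoxy)phenyl]prop-2-yn-1-one | C=C(C)CC[C@H](Cc1c(OCOC)cc(OCc2ccccc2)c(C(=O)C#Cc2ccc(OCOC)cc2)c1OCOC)C(C)=C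
A6 | alternative 3 | methyl (6R)-4-{6-[4-(methoxymethoxy)phenyl]-4-oxo-4H-pyran-2-yl}-9-methyl-3-oxo-6-(prop-1-en-2-yl)dec-9-enoate | COC(=O)CC(=O)C(C[C@@H](CCC(C)=C)C(C)=C)c1cc(=O)cc(-c2ccc(OCOC)cc2)o1
A7 | alternative 3 | 5,7-dihydroxy-2-[4-(methoxymethoxy)phenyl]-8-[(2R)-5-methyl-2-(prop-1-en-2-yl)hex-5-en-1-yl]-4H-chromen-4-one | C=C(C)CC[C@H](Cc1c(O)cc(O)c2c(=O)cc(-c3ccc(OCOC)cc3)oc12)C(C)=C
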